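## Structural features

The target is a 6‑hydroxy‑2,8‑dimethylchroman: a benzene ring (ring A) fused through C4a and C8a to a dihydropyran (ring B) whose O1 joins C8a to the quaternary carbon C2. C2 carries O1, a methyl group, the ring methylene C3 and a nine‑carbon chain C1'–C9'. The chain holds two trisubstituted (E)‑alkenes, C3'=C4' (methyl on C4') and C7'=C8' (methyl on C8'), the second conjugated to the C9' carboxylic acid. C2 is the only stereocentre, (R), with no neighbouring stereocentre to relay from; its two methylene arms (C3 and C1') differ only three atoms out, so making it enantioselectively is the real difficulty, together with keeping both alkenes geometrically pure. Fragile elements are the electron‑rich para‑oxygenated phenol (oxidised to the quinone, most easily as the phenoxide in air), the tertiary alkyl aryl ether at C2 and the trisubstituted alkenes (acid‑sensitive), and the enoic acid. Ring A needs O1 at C8a flanked by the C8 methyl and the C4a–C4 bond, with the hydroxyl at C6 para to O1, so the two oxygens must be told apart. The key step uses the fact that C2 is bonded to O1 and becomes allylic once C1'–C2' is carried as a vinyl group: C2, C1' and C2' can be the three carbons of an allyl ligand on palladium, and the C8a phenol can close ring B by forming O1–C2, so that "methyl or C3 arm" becomes "one face or the other of a planar allyl unit". The vinyl group left on C2 then serves to attach C3'–C9'.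

## Logic of the disconnections

24 ⇒ 23 ⇒ 22. The last operations are the cleavage of the ester O–CH3 bond and of the acetal on the C6 oxygen. The acid and the phenol are the two groups of 24 that interfere with organoboron and palladium chemistry and, as the phenoxide, with air. Masking them reduces the end‑game to two deprotections. The demand is that the acetal leaves under acid mild enough for the alkenes and the tertiary ether, and that 23 is saponified without oxygen.

22 ⇒ 15 + 20. The cut is C2'–C3', an sp3–sp2 bond between the head that carries the stereocentre and a chain that holds both alkenes. C2 is not touched, and each alkene geometry is stored in a small achiral fragment. The gain is a bicyclic fragment with a single reactive group and a seven‑carbon iodo‑dienoate. The demand is that boron goes only to C2' (21) and that the coupling keeps the (E) geometry of 20 and spares its ester.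

15 ⇒ 14. This is the strategic cut, O1–C2. Ring B and the only stereocentre disappear together, and 14 is achiral. C3 and C4 are already saturated, so no later redox adjustment is needed. The demand is a geometrically pure (Z)‑alkene, a free C8a hydroxyl, a leaving group that ionises irreversibly, and conditions under which the two allyl complexes exchange faster than they close.

14 ⇒ 13 ⇒ 12. The cuts are the phenol O–H (Si–O in the forward sense) and the carbonate C–O. The phenol stays silylated while the allylic alcohol is acylated, so only one oxygen can take the methoxycarbonyl group. The demand is a fluoride cleavage mild enough that the liberated phenol does not cyclise without the catalyst, which would give racemic material.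

12 ⇒ 7 + 10. The cut is C3–C2 (chroman numbering), the bond between the arylethyl CH2 and the alkene carbon. The trisubstituted (Z)‑alkene is the hardest element of 14; cutting beside it lets the geometry be made in a four‑carbon piece and transferred by a stereoretentive coupling through 11. This replaces a long linear chain extension by one convergent step. The demand is anti‑Markovnikov hydroboration of the styrene and retention at the iodoalkene.

10 ⇒ 8. The cuts are C–I and C–H across the former alkyne. Hydroxyl‑directed trans‑hydroalumination through 9 can give only the (Z)‑iodoalkene, so geometric purity is secured by mechanism and not by separation.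

7 ⇒ 6 ⇒ 5 ⇒ 4. The cuts are C4=C3 (methylenation), the Si–O bond, and C4a–C4 (ortho‑formylation). The formyl carbon becomes C4. The other ortho position of 4 is blocked by the future C8 methyl, so the substrate itself enforces the regiochemistry.

4 ⇒ 2 ⇒ 1. The cuts are C8a–O1 (through 3) and the acetal O–C bond. O1 is introduced by oxidative replacement of a formyl group after the C6 oxygen has been protected. The two oxygens are therefore distinct by construction, and no selective mono‑protection of a hydroquinone is needed. The demand is aryl migration in preference to hydride migration.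

20 ⇒ 18 ⇒ 16. The cuts are C7'=C8' (olefination through 19), C4'–CH3 and C3'–I (carbometalation–iodination through 17). The demand is syn addition with methyl at the internal carbon and an (E)‑selective olefination.

## Other disconnections considered

Alternative 1: The cut removes three bonds of ring A at once (C4a–C8a, C5–C6, C6–C7) together with ring B. It leads back to the acyclic carbene complex A2, an alkoxy(isopropenyl)carbene of pentacarbonylchromium tied through O1–C2–C3–C4 to a terminal alkyne, with C2 already carrying the whole side chain. In the forward step, heating makes the alkyne insert into the chromium–carbene bond (the tether puts C4a on the carbene carbon C8a), CO inserts to a vinylketene, and electrocyclisation and tautomerisation give the para‑alkoxyphenol A1, the methyl ester of the target, identical with 23.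
- In its favour: it is the most convergent plan, with rings A and B formed in one operation. The substitution pattern (C8 methyl from the isopropenyl group, C6 hydroxyl from CO para to O1) is fixed by mechanism, at least the equal of the formylation regiocontrol of the chosen plan. The C6 hydroxyl appears free, so no phenol protection is needed, which is better than the chosen plan. Only an ester hydrolysis follows, which is also better.
- Against it here: the benzannulation does not create C2. The stereocentre must be made earlier as an acyclic tertiary alcohol whose two CH2CH2 arms differ only at the fourth atom, and no direct catalytic enantioselective method is evident for that. Alkoxycarbenes of tertiary alcohols are hard to form. The side‑chain alkenes, above all the electron‑poor enoate, can intercept the unsaturated chromium intermediates. Chromium is stoichiometric, and oxidative release of the arene must not oxidise the hydroquinone monoether.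
- Comparison: structurally all complexity sits in one acyclic precursor, whereas the chosen plan adds the chain after the stereocentre. Mechanistically it is a stoichiometric zerovalent chromium cascade that is silent on stereochemistry, against a catalytic ring closure that sets it. In step count after the key step the alternative is better, but reaching enantiopure A2 is expected to outweigh that gain.

Alternative 2: The cut is C3=C4 of a 2H‑chromene, leading back to the achiral triene A4, the ether of 3‑methylpenta‑1,4‑dien‑3‑ol with an ortho‑vinylphenol. In the forward step the complex Mo(N‑2,6‑iPr2C6H3)(CHCMe2Ph)(3,3'‑di‑tert‑butyl‑5,5',6,6'‑tetramethylbiphenyl‑2,2'‑diolate) initiates at the styrene, engages one of the two enantiotopic vinyl groups on C2 and releases ethene, giving A3.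
- In its favour: like the chosen plan it sets C2 in the ring‑forming step by catalyst control from an achiral precursor, so on this point the two are equals. A4 has no alkene geometry to control, which is better than the need for pure (Z)‑14. The product keeps the C2 vinyl group, so the same end‑game applies. The silyl ether can leave by fluoride instead of acid, at least the equal of the acetal.
- Against it here: O1–C2 of A4 is a tertiary, doubly allylic aryl ether, hard to form by substitution and prone to sigmatropic shifts. The product is a chromene, so C3=C4 must later be saturated beside the vinyl group (or beside the chain alkenes and the enoate), a chemoselectivity problem the chosen plan avoids because C3 and C4 are sp3 in 14. The molybdenum complex is very air‑ and moisture‑sensitive. The level of enantiotopic‑group selection for an aryl ether with a fully substituted carbinol carbon is as open as the sense of induction in step 10.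
- Comparison: both plans reach a 2‑methyl‑2‑vinyl heterocycle and differ in the bond closed. One is desymmetrising metathesis at a prochiral carbon, the other face selection on an allyl ligand. In step count nothing is gained: an ortho‑vinylphenol is needed in both, the ether formation replaces the coupling with 10, and a reduction is added.

Alternative 3: The cut is C4–C4a, leading back to the spirodienone A6 (methyl on C6 next to the spiro carbon). A6 would come from oxidative dearomatisation of a para‑(3‑hydroxyalkyl)phenol that could be derived from (R)‑linalool A7. In the forward step BF3·OEt2 activates the dienone, C4 shifts from the spiro carbon to the unsubstituted neighbouring carbon while O1 stabilises the cation, and proton loss restores the arene to give A5.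
- In its favour: C2 comes from the chiral pool and takes no part in any bond change, so no asymmetric catalysis is needed; this is better than the chosen plan, provided A7 is enantiomerically pure enough. The C6 hydroxyl is regenerated free, again better. The way to A5 would be shorter than the way to 15.
- Against it here: the shift can go to either ortho carbon, and the methyl‑bearing one is the better cation‑stabilising terminus, so the substrate does not secure the regiochemistry; oxygen migration also competes. The Lewis acid meets a trisubstituted alkene and a tertiary ether that can ionise, which threatens C2. A5 ends in an isopropylidene group, so C5' must be oxidised selectively at the (E)‑methyl and C6'–C9' attached by an sp3–sp3 allylic coupling, several steps with a free oxidisable phenol.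
- Comparison: structurally the head group is bought cheaply and paid for in the side chain, whereas the chosen plan delivers C1'–C2' ready for one coupling with the complete C3'–C9' unit. Mechanistically a cationic rearrangement with two competing termini stands against a ligand‑controlled substitution whose regiochemistry is fixed by ring size. In step count the alternative leads up to A5 and is expected to lose the lead in the chain extension.

Key step: step 10

Assumption: the (1R,2R) ligand is taken to be the enantiomer that converts (Z)‑14 into (S)‑15; the sense of induction is to be confirmed on the first run, and the (1S,2S) ligand replaces it, with nothing else changed, if the opposite sense is found.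

Step 1
Reactants: 1 4-hydroxy-2-methylbenzaldehyde
Product: 2 4-(methoxymethoxy)-2-methylbenzaldehyde
Conditions: MOMCl, i-Pr2NEt, CH2Cl2, 0 °C to rt
Reagents that add atoms: chloromethyl methyl ether, COCCl
Why: O-alkylation of the acidic para-formyl phenol to the MOM acetal; only one hydroxyl is present, so the oxygen that becomes the C6 oxygen is protected without any regiochemical question.

Step 2
Reactants: 2 4-(methoxymethoxy)-2-methylbenzaldehyde
Product: 4 4-(methoxymethoxy)-2-methylphenol, via aryl formate 3 (not isolated)
Conditions: mCPBA, CH2Cl2, 0 °C to rt; then K2CO3, MeOH, rt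
Reagents that add atoms: 3-chloroperoxybenzoic acid, OOC(=O)c1cccc(Cl)c1
Why: Baeyer–Villiger oxidation in which the electron-rich aryl group (para-alkoxy, ortho-methyl) migrates in preference to hydrogen, followed by base-catalysed methanolysis of formate 3; this places the future O1 next to the methyl group with the two ring oxygens already differentiated.

Step 3
Reactants: 4 4-(methoxymethoxy)-2-methylphenol
Product: 5 2-hydroxy-5-(methoxymethoxy)-3-methylbenzaldehyde
Conditions: MgCl2, Et3N, (CH2O)n, MeCN, reflux
Reagents that add atoms: paraformaldehyde (as formaldehyde), C=O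
Why: Magnesium-phenoxide-directed ortho-formylation (Casnati–Skattebøl): formaldehyde is delivered to the only free ortho position, and a second formaldehyde oxidises the benzylic alkoxide by hydride transfer; the basic medium leaves the MOM acetal intact.

Step 4
Reactants: 5 2-hydroxy-5-(methoxymethoxy)-3-methylbenzaldehyde
Product: 6 2-(tert-butyldimethylsilyloxy)-5-(methoxymethoxy)-3-methylbenzaldehyde
Conditions: TBSCl, imidazole, DMAP (cat.), DMF, rt to 40 °C
Reagents that add atoms: tert-butyldimethylsilyl chloride, CC(C)(C)[Si](C)(C)Cl
Why: Imidazole-assisted silylation masks the phenol for the ylide, borane and chloroformate steps and is orthogonal to the MOM acetal because it leaves with fluoride.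

Step 5
Reactants: 6 2-(tert-butyldimethylsilyloxy)-5-(methoxymethoxy)-3-methylbenzaldehyde
Product: 7 tert-butyl[2-ethenyl-4-(methoxymethoxy)-6-methylphenoxy]dimethylsilane
Conditions: Ph3PCH3Br, KN(SiMe3)2, THF, 0 °C to rt
Reagents that add atoms: methyltriphenylphosphonium bromide, C[P+](c1ccccc1)(c1ccccc1)c1ccccc1.[Br-]
Why: Wittig methylenation of a non-enolisable aryl aldehyde; it supplies C3 and a terminal alkene for anti-Markovnikov hydroboration.

Step 6
Reactants: 8 but-2-yn-1-ol
Product: 10 (Z)-3-iodobut-2-en-1-ol, via cyclic alkenylalanate 9 (not isolated)
Conditions: NaAlH2(OCH2CH2OMe)2, THF, 0 °C to rt; then I2, THF, −78 to 0 °C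
Reagents that add atoms: iodine, II
Why: Hydroxyl-directed trans-hydroalumination of the propargylic alcohol puts aluminium on C3 inside the five-membered alkoxyalanate 9, and iodinolysis with retention gives only the (Z)-iodoalkene; this fixes the alkene geometry that the key step needs.

Step 7
Reactants: 7 tert-butyl[2-ethenyl-4-(methoxymethoxy)-6-methylphenoxy]dimethylsilane; 10 (Z)-3-iodobut-2-en-1-ol
Product: 12 (Z)-5-[2-(tert-butyldimethylsilyloxy)-5-(methoxymethoxy)-3-methylphenyl]-3-methylpent-2-en-1-ol, via B-alkyl-9-BBN adduct 11 (not isolated)
Conditions: 9-BBN, THF, rt; then 10, PdCl2(dppf)·CH2Cl2 (5 mol %), K3PO4 (aq), DMF, rt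
Reagents that add atoms: none
Why: 9-BBN adds boron to the terminal carbon of the styrene, and the B-alkyl Suzuki–Miyaura coupling of 11 proceeds with retention at the iodoalkene, so the arylethyl group ends cis to CH2OH, that is (Z); free hydroxyl groups are tolerated under aqueous phosphate.

Step 8
Reactants: 12 (Z)-5-[2-(tert-butyldimethylsilyloxy)-5-(methoxymethoxy)-3-methylphenyl]-3-methylpent-2-en-1-ol
Product: 13 (Z)-5-[2-(tert-butyldimethylsilyloxy)-5-(methoxymethoxy)-3-methylphenyl]-3-methylpent-2-en-1-yl methyl carbonate
Conditions: ClCO2Me, pyridine, CH2Cl2, 0 °C
Reagents that add atoms: methyl chloroformate, COC(=O)Cl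
Why: Acylation of the primary allylic alcohol gives a leaving group that ionises irreversibly with loss of CO2; the phenol is still silylated, so only one oxygen can react.

Step 9
Reactants: 13 (Z)-5-[2-(tert-butyldimethylsilyloxy)-5-(methoxymethoxy)-3-methylphenyl]-3-methylpent-2-en-1-yl methyl carbonate
Product: 14 methyl (Z)-5-[2-hydroxy-5-(methoxymethoxy)-3-methylphenyl]-3-methylpent-2-enyl carbonate
Conditions: n-Bu4NF, AcOH (1:1), THF, 0 °C
Reagents that add atoms: none
Why: Fluoride cleaves the aryl Si–O bond; acetic acid keeps the liberated phenol protonated, so neither methoxycarbonyl transfer nor uncatalysed closure onto the allylic carbonate is expected, and the MOM acetal is inert to fluoride.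

Step 10
Reactants: 14 methyl (Z)-5-[2-hydroxy-5-(methoxymethoxy)-3-methylphenyl]-3-methylpent-2-enyl carbonate
Product: 15 (S)-6-(methoxymethoxy)-2,8-dimethyl-2-vinylchroman
Conditions: Pd2(dba)3·CHCl3 (2 mol %), (1R,2R)-N,N'-(cyclohexane-1,2-diyl)bis[2-(diphenylphosphino)benzamide] (6 mol %), AcOH (1 equiv), CH2Cl2 (0.05 M), rt
Reagents that add atoms: none
Why: Zerovalent palladium carrying the chiral bisphosphine ionises the allylic carbonate anti to the leaving group, with loss of CO2 and methoxide, to a cationic η3-allyl complex of divalent palladium spanning C2, C1' and C2'. The two diastereomeric complexes, which hold the metal on opposite faces of the allyl unit, interconvert by η3–η1–η3 slippage through the σ-bonded CH2 terminus, a process that changes the face but not the (Z) arrangement at the disubstituted terminus; acetic acid keeps the phenoxide concentration low so that this exchange is faster than ring closure (Curtin–Hammett regime). The phenol oxygen then attacks the methyl-bearing terminus anti to the metal in a 6-exo closure that forms O1–C2 and ring B; attack at the CH2 terminus would need an eight-membered ring and is not expected to compete, so the regioselectivity is secured by ring size. The new quaternary stereocentre C2 is controlled by the chiral pocket of the ligand, which selects the faster-closing complex, and by nothing in the substrate, which is achiral. The step needs enantioselectivity and regioselectivity: the first rests on the geometric purity of the (Z)-alkene fixed in steps 6 and 7, so that one ligand enantiomer maps onto one product enantiomer, and the second on the tether length. The closest known reaction type is the palladium-catalysed asymmetric allylic alkylation of phenols in its intramolecular form, which turns trisubstituted allyl carbonates with an ortho-tethered phenol into 2-methyl-2-vinylchromans. The MOM acetal, the electron-rich arene and the product vinyl group are inert to the catalyst at room temperature.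

Step 11
Reactants: 16 pent-4-yn-1-ol
Product: 18 (E)-5-iodo-4-methylpent-4-en-1-ol, via alkenylalane 17 (not isolated)
Conditions: AlMe3 (3 equiv), Cp2ZrCl2 (0.25 equiv), CH2Cl2, 0 °C to rt; then I2, THF, −30 to 0 °C; K2CO3 (aq)
Reagents that add atoms: trimethylaluminium, C[Al](C)C; iodine, II
Why: Zirconium-catalysed carboalumination (Negishi) adds methyl and aluminium syn across the terminal alkyne with methyl at the internal carbon (17), and iodinolysis with retention gives the (E)-2-methyl-1-iodoalkene; the hydroxyl is carried as its aluminium alkoxide.

Step 12
Reactants: 18 (E)-5-iodo-4-methylpent-4-en-1-ol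
Product: 20 methyl (2E,6E)-7-iodo-2,6-dimethylhepta-2,6-dienoate, via (E)-5-iodo-4-methylpent-4-enal 19 (not isolated)
Conditions: PhI(OAc)2, TEMPO (10 mol %), CH2Cl2, rt; then Ph3P=C(CH3)CO2Me, rt to 40 °C
Reagents that add atoms: methyl 2-(triphenylphosphoranylidene)propanoate, COC(=O)C(C)=P(c1ccccc1)(c1ccccc1)c1ccccc1
Why: TEMPO-catalysed oxidation stops at aldehyde 19, which is trapped in the same flask by the stabilised ylide in an (E)-selective Wittig reaction that forms C7'=C8'; the iodoalkene is untouched by either reagent.

Step 13
Reactants: 15 (S)-6-(methoxymethoxy)-2,8-dimethyl-2-vinylchroman; 20 methyl (2E,6E)-7-iodo-2,6-dimethylhepta-2,6-dienoate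
Product: 22 methyl (2E,6E)-9-[(2R)-6-(methoxymethoxy)-2,8-dimethylchroman-2-yl]-2,6-dimethylnona-2,6-dienoate, via B-alkyl-9-BBN adduct 21 (not isolated)
Conditions: 9-BBN, THF, rt to 50 °C; then 20, PdCl2(dppf)·CH2Cl2 (5 mol %), AsPh3 (10 mol %), K3PO4 (aq), DMF, rt
Reagents that add atoms: none
Why: Anti-Markovnikov hydroboration of the vinyl group and B-alkyl Suzuki–Miyaura coupling with retention of the (E) geometry of 20 form C2'–C3'. C2 is not involved and keeps its configuration; its descriptor changes from S in 15 to R in 21 and 22 only because the side chain now ranks below C3.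

Step 14
Reactants: 22 methyl (2E,6E)-9-[(2R)-6-(methoxymethoxy)-2,8-dimethylchroman-2-yl]-2,6-dimethylnona-2,6-dienoate
Product: 23 methyl (2E,6E)-9-[(2R)-6-hydroxy-2,8-dimethylchroman-2-yl]-2,6-dimethylnona-2,6-dienoate
Conditions: HCl (2 M in MeOH), MeOH/THF, rt to 40 °C
Reagents that add atoms: none
Why: Acid-catalysed acetal exchange with methanol removes the MOM group as dimethoxymethane; at this acidity and temperature the trisubstituted alkenes, the enoate and the tertiary aryl ether are expected to persist.

Step 15
Reactants: 23 methyl (2E,6E)-9-[(2R)-6-hydroxy-2,8-dimethylchroman-2-yl]-2,6-dimethylnona-2,6-dienoate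
Product: 24 (2E,6E)-9-[(2R)-6-hydroxy-2,8-dimethylchroman-2-yl]-2,6-dimethylnona-2,6-dienoic acid (CNP0176653.1)
Conditions: LiOH·H2O, THF/MeOH/H2O (degassed, argon), 45 °C; then HCl (1 M) to pH 3
Reagents that add atoms: lithium hydroxide (its oxygen becomes the carboxyl OH), [Li+].[OH-]
Why: Saponification of the methyl enoate by acyl–oxygen cleavage, run oxygen-free because the chromanol is easily oxidised as its phenoxide; neither C2 nor the alkene geometries are touched.

Compound list

1 | 4-hydroxy-2-methylbenzaldehyde | Cc1cc(O)ccc1C=O | starting material
2 | 4-(methoxymethoxy)-2-methylbenzaldehyde | COCOc1ccc(C=O)c(C)c1 | intermediate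
3 | 4-(methoxymethoxy)-2-methylphenyl formate | COCOc1ccc(OC=O)c(C)c1 | intermediate (not isolated)
4 | 4-(methoxymethoxy)-2-methylphenol | COCOc1ccc(O)c(C)c1 | intermediate
5 | 2-hydroxy-5-(methoxymethoxy)-3-methylbenzaldehyde | COCOc1cc(C)c(O)c(C=O)c1 | intermediate
6 | 2-(tert-butyldimethylsilyloxy)-5-(methoxymethoxy)-3-methylbenzaldehyde | COCOc1cc(C)c(O[Si](C)(C)C(C)(C)C)c(C=O)c1 | intermediate
7 | tert-butyl[2-ethenyl-4-(methoxymethoxy)-6-methylphenoxy]dimethylsilane | COCOc1cc(C)c(O[Si](C)(C)C(C)(C)C)c(C=C)c1 | intermediate
8 | but-2-yn-1-ol | CC#CCO | starting material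
9 | sodium 2,2-bis(2-methoxyethoxy)-3-methyl-2,5-dihydro-1,2-oxaluminol-2-uide (cyclic (Z)-alkenylalanate) | CC1=CCO[Al-]1(OCCOC)OCCOC.[Na+] | intermediate (not isolated)
10 | (Z)-3-iodobut-2-en-1-ol | C/C(I)=C/CO | intermediate
11 | 9-{2-[2-(tert-butyldimethylsilyloxy)-5-(methoxymethoxy)-3-methylphenyl]ethyl}-9-borabicyclo[3.3.1]nonane | COCOc1cc(C)c(O[Si](C)(C)C(C)(C)C)c(CCB2C3CCCC2CCC3)c1 | intermediate (not isolated)
12 | (Z)-5-[2-(tert-butyldimethylsilyloxy)-5-(methoxymethoxy)-3-methylphenyl]-3-methylpent-2-en-1-ol | COCOc1cc(C)c(O[Si](C)(C)C(C)(C)C)c(CC/C(C)=C\CO)c1 | intermediate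
13 | (Z)-5-[2-(tert-butyldimethylsilyloxy)-5-(methoxymethoxy)-3-methylphenyl]-3-methylpent-2-en-1-yl methyl carbonate | COCOc1cc(C)c(O[Si](C)(C)C(C)(C)C)c(CC/C(C)=C\COC(=O)OC)c1 | intermediate
14 | methyl (Z)-5-[2-hydroxy-5-(methoxymethoxy)-3-methylphenyl]-3-methylpent-2-enyl carbonate | COCOc1cc(C)c(O)c(CC/C(C)=C\COC(=O)OC)c1 | intermediate (precursor of the key step)
15 | (S)-6-(methoxymethoxy)-2,8-dimethyl-2-vinylchroman | C=C[C@]1(C)CCc2cc(OCOC)cc(C)c2O1 | intermediate (product of the key step)
16 | pent-4-yn-1-ol | C#CCCCO | starting material
17 | dimethyl[(E)-5-(dimethylalumanyloxy)-2-methylpent-1-en-1-yl]alumane | C[Al](C)/C=C(\C)CCCO[Al](C)C | intermediate (not isolated)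
18 | (E)-5-iodo-4-methylpent-4-en-1-ol | I/C=C(\C)CCCO | intermediate
19 | (E)-5-iodo-4-methylpent-4-enal | I/C=C(\C)CCC=O | intermediate (not isolated)
20 | methyl (2E,6E)-7-iodo-2,6-dimethylhepta-2,6-dienoate | I/C=C(\C)CC/C=C(\C)C(=O)OC | intermediate
21 | 9-{2-[(2R)-6-(methoxymethoxy)-2,8-dimethylchroman-2-yl]ethyl}-9-borabicyclo[3.3.1]nonane | B1(C2CCCC1CCC2)CC[C@]3(C)CCc4cc(OCOC)cc(C)c4O3 | intermediate (not isolated)
22 | methyl (2E,6E)-9-[(2R)-6-(methoxymethoxy)-2,8-dimethylchroman-2-yl]-2,6-dimethylnona-2,6-dienoate | C/C(=C\CC[C@]1(C)CCc2cc(OCOC)cc(C)c2O1)CC/C=C(\C)C(=O)OC | intermediate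
23 | methyl (2E,6E)-9-[(2R)-6-hydroxy-2,8-dimethylchroman-2-yl]-2,6-dimethylnona-2,6-dienoate | C/C(=C\CC[C@]1(C)CCc2cc(O)cc(C)c2O1)CC/C=C(\C)C(=O)OC | intermediate
24 | (2E,6E)-9-[(2R)-6-hydroxy-2,8-dimethylchroman-2-yl]-2,6-dimethylnona-2,6-dienoic acid | C/C(=C\CC[C@]1(C)CCc2cc(O)cc(C)c2O1)CC/C=C(\C)C(=O)O | target

Total step count: 15. Longest linear sequence: 12 steps (1 to 5, 7 to 10, 13 to 15); steps 6, 11 and 12 prepare the two coupling partners.

Least certain steps

Step 10 (key step). What may go wrong: ring closure outrunning the exchange of the two diastereomeric allyl complexes, or a share of uncatalysed or ligand-free closure, either of which erodes the enantioselectivity; an inverted sense of induction is handled by the antipodal ligand. The fallback sets C2 by a different, known principle and sets out from 12. Sharpless asymmetric epoxidation (Ti(OiPr)4, L-(+)-diethyl tartrate, t-BuOOH, 4 Å sieves, CH2Cl2, −20 °C) should give [(2S,3R)-3-{2-[2-(tert-butyldimethylsilyloxy)-5-(methoxymethoxy)-3-methylphenyl]ethyl}-3-methyloxiran-2-yl]methanol F1. Buffered fluoride (n-Bu4NF/AcOH, THF) would free the phenol to [(2S,3R)-3-{2-[2-hydroxy-5-(methoxymethoxy)-3-methylphenyl]ethyl}-3-methyloxiran-2-yl]methanol F2. Catalytic camphorsulfonic acid in CH2Cl2 at 0 °C should then close ring B by 6-exo attack of the phenol oxygen on the tertiary epoxide carbon with inversion, giving (1S)-1-[(2S)-6-(methoxymethoxy)-2,8-dimethylchroman-2-yl]ethane-1,2-diol F3. NaIO4 in THF/H2O cleaves the diol to (2S)-6-(methoxymethoxy)-2,8-dimethylchroman-2-carbaldehyde F4, which has no α-hydrogen, and Wittig methylenation (Ph3P=CH2, THF) comes back to the route at 15. The configuration then follows from the facial rule of the epoxidation and the inversion at C2, which also gives an independent check of the sense of induction in step 10.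

Step 9. What may go wrong: attack of the liberated phenoxide on the allylic carbonate (methoxycarbonyl transfer to the phenol, or closure without the catalyst to racemic chroman) before the fluoride is consumed. The fallback reverses the order of events and sets out from 12. n-Bu4NF in THF removes the silyl group first to give 2-[(Z)-5-hydroxy-3-methylpent-3-enyl]-4-(methoxymethoxy)-6-methylphenol F5. Chemoselective acylation of the primary allylic hydroxyl (ClCO2Me, 1.05 equiv, pyridine, CH2Cl2, −20 °C; the doubly ortho-substituted phenol reacts much more slowly) then comes back at 14, with fluoride never in contact with the carbonate.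

Step 13. What may go wrong: slow transmetalation of the alkylborane next to the quaternary carbon, so that protodeboronation, β-hydride elimination and base-induced loss of the ester of 20 compete. The fallback is a base-free organozinc coupling that sets out from 15. The same hydroboration to 21 followed by NaOH/H2O2 gives 2-[(2S)-6-(methoxymethoxy)-2,8-dimethylchroman-2-yl]ethan-1-ol F6. I2, PPh3 and imidazole convert it into (2S)-2-(2-iodoethyl)-6-(methoxymethoxy)-2,8-dimethylchroman F7. Zn dust with LiCl in THF inserts to {2-[(2S)-6-(methoxymethoxy)-2,8-dimethylchroman-2-yl]ethyl}zinc iodide F8, and Negishi coupling with 20 catalysed by Pd(PPh3)4 comes back at 22.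

Step 14. What may go wrong: acid-promoted side reactions if acetal cleavage is slow, namely protonation of the C3'=C4' alkene followed by cyclisation or addition of methanol, or ionisation of the tertiary C2–O1 ether with loss of configuration. The fallback exchanges the protecting group at a robust stage and sets out from 15, where only a vinyl group is present. The same HCl/MeOH treatment gives (2S)-2,8-dimethyl-2-vinylchroman-6-ol F9. TIPSCl and imidazole in DMF give triisopropyl{[(2S)-2,8-dimethyl-2-vinylchroman-6-yl]oxy}silane F10. 9-BBN gives 9-{2-[(2R)-2,8-dimethyl-6-(triisopropylsilyloxy)chroman-2-yl]ethyl}-9-borabicyclo[3.3.1]nonane F11, which is coupled with 20 as in step 13 to methyl (2E,6E)-9-[(2R)-2,8-dimethyl-6-(triisopropylsilyloxy)chroman-2-yl]-2,6-dimethylnona-2,6-dienoate F12. n-Bu4NF in THF then removes the silyl group and comes back at 23, so that no acid meets the polyene.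

Further compounds

F1 | step 10 | [(2S,3R)-3-{2-[2-(tert-butyldimethylsilyloxy)-5-(methoxymethoxy)-3-methylphenyl]ethyl}-3-methyloxiran-2-yl]methanol | C[C@]1(CCc2cc(OCOC)cc(C)c2O[Si](C)(C)C(C)(C)C)O[C@H]1CO
F2 | step 10 | [(2S,3R)-3-{2-[2-hydroxy-5-(methoxymethoxy)-3-methylphenyl]ethyl}-3-methyloxiran-2-yl]methanol | C[C@]1(CCc2cc(OCOC)cc(C)c2O)O[C@H]1CO
F3 | step 10 | (1S)-1-[(2S)-6-(methoxymethoxy)-2,8-dimethylchroman-2-yl]ethane-1,2-diol | OC[C@H](O)[C@]1(C)CCc2cc(OCOC)cc(C)c2O1
F4 | step 10 | (2S)-6-(methoxymethoxy)-2,8-dimethylchroman-2-carbaldehyde | O=C[C@]1(C)CCc2cc(OCOC)cc(C)c2O1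
F5 | step 9 | 2-[(Z)-5-hydroxy-3-methylpent-3-enyl]-4-(methoxymethoxy)-6-methylphenol | COCOc1cc(C)c(O)c(CC/C(C)=C\CO)c1
F6 | step 13 | 2-[(2S)-6-(methoxymethoxy)-2,8-dimethylchroman-2-yl]ethan-1-ol | OCC[C@]1(C)CCc2cc(OCOC)cc(C)c2O1
F7 | step 13 | (2S)-2-(2-iodoethyl)-6-(methoxymethoxy)-2,8-dimethylchroman | ICC[C@]1(C)CCc2cc(OCOC)cc(C)c2O1
F8 | step 13 | {2-[(2S)-6-(methoxymethoxy)-2,8-dimethylchroman-2-yl]ethyl}zinc iodide | I[Zn]CC[C@]1(C)CCc2cc(OCOC)cc(C)c2O1
F9 | step 14 | (2S)-2,8-dimethyl-2-vinylchroman-6-ol | C=C[C@]1(C)CCc2cc(O)cc(C)c2O1
F10 | step 14 | triisopropyl{[(2S)-2,8-dimethyl-2-vinylchroman-6-yl]oxy}silane | C=C[C@]1(C)CCc2cc(O[Si](C(C)C)(C(C)C)C(C)C)cc(C)c2O1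
F11 | step 14 | 9-{2-[(2R)-2,8-dimethyl-6-(triisopropylsilyloxy)chroman-2-yl]ethyl}-9-borabicyclo[3.3.1]nonane | B1(C2CCCC1CCC2)CC[C@]3(C)CCc4cc(O[Si](C(C)C)(C(C)C)C(C)C)cc(C)c4O3
F12 | step 14 | methyl (2E,6E)-9-[(2R)-2,8-dimethyl-6-(triisopropylsilyloxy)chroman-2-yl]-2,6-dimethylnona-2,6-dienoate | C/C(=C\CC[C@]1(C)CCc2cc(O[Si](C(C)C)(C(C)C)C(C)C)cc(C)c2O1)CC/C=C(\C)C(=O)OC
A1 | alternative 1 | methyl (2E,6E)-9-[(2R)-6-hydroxy-2,8-dimethylchroman-2-yl]-2,6-dimethylnona-2,6-dienoate | C/C(=C\CC[C@]1(C)CCc2cc(O)cc(C)c2O1)CC/C=C(\C)C(=O)OC
A2 | alternative 1 | pentacarbonyl{(prop-1-en-2-yl)[(2E,6E,10R)-1-methoxy-2,6,10-trimethyl-1-oxotetradeca-2,6-dien-13-yn-10-yloxy]methylidene}chromium | COC(=O)/C(C)=C/CC/C(C)=C/CC[C@](C)(CCC#C)OC(C(C)=C)=[Cr](=C=O)(=C=O)(=C=O)(=C=O)=C=O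
A3 | alternative 2 | (R)-2,8-dimethyl-6-(triisopropylsilyloxy)-2-vinyl-2H-chromene | C=C[C@]1(C)C=Cc2cc(O[Si](C(C)C)(C(C)C)C(C)C)cc(C)c2O1
A4 | alternative 2 | triisopropyl{3-methyl-4-[(3-methylpenta-1,4-dien-3-yl)oxy]-5-vinylphenoxy}silane | C=CC(C)(C=C)Oc1c(C)cc(O[Si](C(C)C)(C(C)C)C(C)C)cc1C=C
A5 | alternative 3 | (R)-2,8-dimethyl-2-(4-methylpent-3-enyl)chroman-6-ol | CC(C)=CCC[C@]1(C)CCc2cc(O)cc(C)c2O1
A6 | alternative 3 | (2R)-2,6-dimethyl-2-(4-methylpent-3-enyl)-1-oxaspiro[4.5]deca-6,9-dien-8-one (either configuration at the spiro carbon) | CC(C)=CCC[C@]1(C)CCC2(O1)C=CC(=O)C=C2C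
A7 | alternative 3 | (R)-linalool, (3R)-3,7-dimethylocta-1,6-dien-3-ol | C=C[C@](C)(O)CCC=C(C)C
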